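**Plan**

- Retrosynthesis: the benzyl ethers come off last. The ketone–ring D bond is cut to an aryl bromide and a Weinreb amide, O1–C2 to a phenol and a p-alkoxybenzylic alcohol, and C2–ring B to a lactol and an aryl Grignard reagent.
- The lactol is cut at C4–C4a and O1–C2 into resorcinol and a ring D cinnamaldehyde, whose C=C bond goes back to a brominated phloroglucinaldehyde tribenzyl ether.
- Enabling feature: ring A is a resorcinol whose nucleophilic carbon C4a and neighbouring oxygen O1 flank the unit C4–C3–C2. With ring D on C4 and C2 as an aldehyde, that unit is a β-aryl enal.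
- Forward: rings A, B and D are bought. Ring C is the only ring made, first as a lactol (step 4), then opened by the Grignard reagent and closed again as the flavan (step 7). The C12 chain is joined in step 10.
- Stereochemistry: C4 (R) comes from the S-configured diarylprolinol silyl ether in step 4. C2 (R) is set under control of C4 in the reversible acid closure to the 2,4-cis flavan.

Key step: step 4

Assumption: rotation about the C4–ring D bond is taken to be fast at room temperature, so C2 and C4 are the only stereogenic elements. The bromine on ring D is a spectator in step 4 and fixes the site of acylation in step 10.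

**Route**

Step 1
Reactants: 1 2,4,6-trihydroxybenzaldehyde
Product: 2 2,4,6-tris(benzyloxy)benzaldehyde
Conditions: BnBr (3.5 equiv), K2CO3 (4 equiv), DMF, 60 °C
Reagents that add atoms: benzyl bromide, BrCc1ccccc1
Why: Williamson ether synthesis, in which the formyl group lowers the nucleophilicity of the ring carbons so that the phenoxides alkylate on oxygen, and warming brings the two hydrogen-bonded ortho hydroxyls to full conversion.

Step 2
Reactants: 2 2,4,6-tris(benzyloxy)benzaldehyde
Product: 3 2,4,6-tris(benzyloxy)-3-bromobenzaldehyde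
Conditions: NBS (1.0 equiv), MeCN, 0 °C to rt
Reagents that add atoms: N-bromosuccinimide, O=C1CCC(=O)N1Br
Why: Electrophilic aromatic bromination at C3 (equivalent to C5), which lies ortho or para to all three benzyloxy groups, with one equivalent of NBS in a polar solvent so that the ring and not a benzylic position reacts and the first bromine slows a second substitution.

Step 3
Reactants: 3 2,4,6-tris(benzyloxy)-3-bromobenzaldehyde
Product: 4 (2E)-3-[2,4,6-tris(benzyloxy)-3-bromophenyl]prop-2-enal
Conditions: Ph3P=CHCHO (1.3 equiv), toluene, 90 °C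
Reagents that add atoms: (triphenylphosphoranylidene)acetaldehyde, O=CC=P(c1ccccc1)(c1ccccc1)c1ccccc1
Why: Wittig olefination with a formyl-stabilised ylide, which should give the E-enal, the limited excess of ylide keeping a second homologation of the product in check.

Step 4
Reactants: 4 (2E)-3-[2,4,6-tris(benzyloxy)-3-bromophenyl]prop-2-enal; 5 resorcinol
Product: 8 (4R)-4-[2,4,6-tris(benzyloxy)-3-bromophenyl]chromane-2,7-diol (lactol as a mixture of C2 epimers), via iminium benzoate 6 (not isolated), via ring-open aldehyde 7 (not isolated)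
Conditions: (S)-2-[diphenyl(trimethylsilyloxy)methyl]pyrrolidine (20 mol%), PhCO2H (20 mol%), 5 (3 equiv), CH2Cl2/MeCN 4:1, 0 °C to rt
Reagents that add atoms: none
Why: Condensation of the secondary amine with enal 4 gives the E-configured iminium ion 6, whose lowered LUMO is attacked at the β-carbon by resorcinol through its C4 (ortho to one hydroxyl, para to the other), forming C4–C4a; hydrolysis of the resulting enamine releases aldehyde 7 and the catalyst. The closest known reaction type is the diarylprolinol silyl ether catalysed Friedel–Crafts alkylation and hemiacetalisation of electron-rich phenols and naphthols with β-aryl enals, which gives 4-arylchroman-2-ols. Ring C closes when the phenolic oxygen next to the new bond adds to the aldehyde carbonyl of 7 in a 6-exo-trig hemiacetalisation, forming O1–C2. C4 is controlled by the catalyst: the silyloxydiphenylmethyl group of the S-configured pyrrolidine covers the Re face of the β-carbon (aryl > Cα > H), so the arene should add to the Si face and give 4R, while C2 of the lactol is left uncontrolled because it is reset in step 7. The step needs 1,4- over 1,2-addition, C- over O-alkylation, attack at C4 and not C2 of resorcinol, and mono- over bis-alkylation; these rest on the soft iminium acceptor, on irreversible C–C bond formation against reversible oxa-Michael addition, on the crowding of the carbon between the two hydroxyls, and on the excess of the symmetric diol, whose two reactive carbons are equivalent.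

Step 5
Reactants: 9 1-(benzyloxy)-4-bromobenzene
Product: 10 [4-(benzyloxy)phenyl]magnesium bromide (THF solution, titrated and used as such)
Conditions: Mg turnings (1.2 equiv), 1,2-dibromoethane (cat.), THF, 40 °C to rt
Reagents that add atoms: magnesium, [Mg]
Why: Grignard reagent formation by insertion of magnesium into the aryl C–Br bond, to which the benzyl aryl ether is inert.

Step 6
Reactants: 8 (4R)-4-[2,4,6-tris(benzyloxy)-3-bromophenyl]chromane-2,7-diol; 10 [4-(benzyloxy)phenyl]magnesium bromide
Product: 12 4-[(1R)-3-[4-(benzyloxy)phenyl]-1-[2,4,6-tris(benzyloxy)-3-bromophenyl]-3-hydroxypropyl]benzene-1,3-diol (both carbinol epimers), via magnesium phenoxide aldehyde 11 (not isolated)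
Conditions: 10 (4 equiv), THF, 0 °C to rt; sat. aq. NH4Cl
Reagents that add atoms: none
Why: Grignard addition to a lactol, in which two equivalents of 10 deprotonate the phenol and the hemiacetal, the magnesium lactolate opens to the ring-open aldehyde as its bis(bromomagnesium) phenoxide 11 and a further equivalent adds to the carbonyl of 11, the ring D bromide being inert to an arylmagnesium halide at this temperature and the new carbinol centre being formed as a mixture that step 7 makes irrelevant.

Step 7
Reactants: 12 4-[(1R)-3-[4-(benzyloxy)phenyl]-1-[2,4,6-tris(benzyloxy)-3-bromophenyl]-3-hydroxypropyl]benzene-1,3-diol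
Product: 13 (2R,4R)-2-[4-(benzyloxy)phenyl]-4-[2,4,6-tris(benzyloxy)-3-bromophenyl]chroman-7-ol (2,4-cis)
Conditions: p-TsOH·H2O (10 mol%), CH2Cl2 (0.01 M), 0 °C to rt
Reagents that add atoms: none
Why: Intramolecular SN1-type dehydrative etherification, in which the p-benzyloxybenzylic C–OH bond ionises under mild acid and the ring A hydroxyl ortho to the side chain closes ring C through a chair-like arrangement with both aryl groups equatorial, and because the benzylic O1–C2 bond re-ionises under the same conditions both carbinol epimers of 12 should converge, under control of C4, on the 2,4-cis isomer (2R), the low acid loading and high dilution sparing the C4–ring D bond and suppressing intermolecular arylation.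

Step 8
Reactants: 13 (2R,4R)-2-[4-(benzyloxy)phenyl]-4-[2,4,6-tris(benzyloxy)-3-bromophenyl]chroman-7-ol
Product: 14 (2R,4R)-7-(benzyloxy)-2-[4-(benzyloxy)phenyl]-4-[2,4,6-tris(benzyloxy)-3-bromophenyl]chromane
Conditions: BnBr (1.2 equiv), K2CO3 (2 equiv), DMF, rt
Reagents that add atoms: benzyl bromide, BrCc1ccccc1
Why: Williamson etherification of the only remaining phenol, which removes the acidic proton before the organolithium step under conditions too mild to touch C2 or C4.

Step 9
Reactants: 15 dodecanoyl chloride
Product: 16 N-methoxy-N-methyldodecanamide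
Conditions: MeNHOMe·HCl (1.1 equiv), Et3N (2.2 equiv), CH2Cl2, 0 °C to rt
Reagents that add atoms: N,O-dimethylhydroxylamine hydrochloride, CNOC.Cl
Why: N-acylation of N,O-dimethylhydroxylamine by an acid chloride, the standard preparation of a Weinreb amide.

Step 10
Reactants: 14 (2R,4R)-7-(benzyloxy)-2-[4-(benzyloxy)phenyl]-4-[2,4,6-tris(benzyloxy)-3-bromophenyl]chromane; 16 N-methoxy-N-methyldodecanamide
Product: 19 1-{2,4,6-tris(benzyloxy)-3-[(2R,4R)-7-(benzyloxy)-2-[4-(benzyloxy)phenyl]chroman-4-yl]phenyl}dodecan-1-one, via aryllithium 17 (not isolated), via tetrahedral lithium adduct 18 (not isolated)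
Conditions: n-BuLi (1.1 equiv), THF, −78 °C, 15 min; 16 (1.5 equiv), −78 to 0 °C; sat. aq. NH4Cl
Reagents that add atoms: none
Why: Bromine–lithium exchange followed by Weinreb ketone synthesis, in which exchange at −78 °C is far faster than benzylic deprotonation, aryllithium 17 is held between two ortho benzyloxy groups and the chelated adduct 18 persists until the quench, so that no tertiary alcohol forms and the acyl group enters ring D only at the carbon that carried bromine.

Step 11
Reactants: 19 1-{2,4,6-tris(benzyloxy)-3-[(2R,4R)-7-(benzyloxy)-2-[4-(benzyloxy)phenyl]chroman-4-yl]phenyl}dodecan-1-one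
Product: 20 1-{2,4,6-trihydroxy-3-[(2R,4R)-7-hydroxy-2-(4-hydroxyphenyl)chroman-4-yl]phenyl}dodecan-1-one (CNP0293819.1)
Conditions: H2 (1 atm), 10% Pd/C, EtOAc/MeOH 1:1, rt
Reagents that add atoms: none
Why: Catalytic hydrogenolysis of the five benzyl ethers over palladium on carbon at atmospheric pressure, which the ketone (conjugated with and hydrogen-bonded to the phloroglucinol ring) and the cyclic benzylic ether O1–C2 are expected to survive on short exposure in a neutral solvent, with neither stereocentre touched.

**Compound list**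

1 | 2,4,6-trihydroxybenzaldehyde | O=Cc1c(O)cc(O)cc1O | starting material
2 | 2,4,6-tris(benzyloxy)benzaldehyde | O=Cc1c(OCc2ccccc2)cc(OCc2ccccc2)cc1OCc1ccccc1 | intermediate
3 | 2,4,6-tris(benzyloxy)-3-bromobenzaldehyde | O=Cc1c(OCc2ccccc2)c(Br)c(OCc2ccccc2)cc1OCc1ccccc1 | intermediate
4 | (2E)-3-[2,4,6-tris(benzyloxy)-3-bromophenyl]prop-2-enal | O=C/C=C/c1c(OCc2ccccc2)c(Br)c(OCc2ccccc2)cc1OCc1ccccc1 | intermediate
5 | resorcinol | Oc1cccc(O)c1 | starting material
6 | (2S)-1-{(2E)-3-[2,4,6-tris(benzyloxy)-3-bromophenyl]prop-2-en-1-ylidene}-2-[diphenyl(trimethylsilyloxy)methyl]pyrrolidinium benzoate | C[Si](C)(C)OC(c1ccccc1)(c1ccccc1)[C@@H]1CCC[N+]1=C/C=C/c1c(OCc2ccccc2)c(Br)c(OCc2ccccc2)cc1OCc1ccccc1.[O-]C(=O)c1ccccc1 | intermediate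
7 | (3R)-3-[2,4,6-tris(benzyloxy)-3-bromophenyl]-3-(2,4-dihydroxyphenyl)propanal | O=CC[C@@H](c1c(OCc2ccccc2)c(Br)c(OCc2ccccc2)cc1OCc1ccccc1)c1ccc(O)cc1O | intermediate
8 | (4R)-4-[2,4,6-tris(benzyloxy)-3-bromophenyl]chromane-2,7-diol (C2 epimers) | OC1C[C@@H](c2c(OCc3ccccc3)c(Br)c(OCc3ccccc3)cc2OCc2ccccc2)c2ccc(O)cc2O1 | intermediate
9 | 1-(benzyloxy)-4-bromobenzene | Brc1ccc(OCc2ccccc2)cc1 | starting material
10 | [4-(benzyloxy)phenyl]magnesium bromide | Br[Mg]c1ccc(OCc2ccccc2)cc1 | intermediate
11 | bis(bromomagnesium) 4-{(1R)-3-oxo-1-[2,4,6-tris(benzyloxy)-3-bromophenyl]propyl}benzene-1,3-diolate (ring-open aldehyde as its magnesium phenoxide) | O=CC[C@@H](c1c(OCc2ccccc2)c(Br)c(OCc2ccccc2)cc1OCc1ccccc1)c1ccc(O[Mg]Br)cc1O[Mg]Br | intermediate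
12 | 4-[(1R)-3-[4-(benzyloxy)phenyl]-1-[2,4,6-tris(benzyloxy)-3-bromophenyl]-3-hydroxypropyl]benzene-1,3-diol (carbinol epimers) | OC(C[C@@H](c1c(OCc2ccccc2)c(Br)c(OCc2ccccc2)cc1OCc1ccccc1)c1ccc(O)cc1O)c1ccc(OCc2ccccc2)cc1 | intermediate
13 | (2R,4R)-2-[4-(benzyloxy)phenyl]-4-[2,4,6-tris(benzyloxy)-3-bromophenyl]chroman-7-ol | Brc1c(OCc2ccccc2)cc(OCc2ccccc2)c([C@@H]2C[C@H](c3ccc(OCc4ccccc4)cc3)Oc3cc(O)ccc32)c1OCc1ccccc1 | intermediate
14 | (2R,4R)-7-(benzyloxy)-2-[4-(benzyloxy)phenyl]-4-[2,4,6-tris(benzyloxy)-3-bromophenyl]chromane | Brc1c(OCc2ccccc2)cc(OCc2ccccc2)c([C@@H]2C[C@H](c3ccc(OCc4ccccc4)cc3)Oc3cc(OCc4ccccc4)ccc32)c1OCc1ccccc1 | intermediate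
15 | dodecanoyl chloride | CCCCCCCCCCCC(=O)Cl | starting material
16 | N-methoxy-N-methyldodecanamide | CCCCCCCCCCCC(=O)N(C)OC | intermediate
17 | {2,4,6-tris(benzyloxy)-3-[(2R,4R)-7-(benzyloxy)-2-[4-(benzyloxy)phenyl]chroman-4-yl]phenyl}lithium | [Li]c1c(OCc2ccccc2)cc(OCc2ccccc2)c([C@@H]2C[C@H](c3ccc(OCc4ccccc4)cc3)Oc3cc(OCc4ccccc4)ccc32)c1OCc1ccccc1 | intermediate
18 | lithium 1-{2,4,6-tris(benzyloxy)-3-[(2R,4R)-7-(benzyloxy)-2-[4-(benzyloxy)phenyl]chroman-4-yl]phenyl}-1-[methoxy(methyl)amino]dodecan-1-olate (epimers at the carbinolamine carbon) | CCCCCCCCCCCC(O[Li])(N(C)OC)c1c(OCc2ccccc2)cc(OCc2ccccc2)c([C@@H]2C[C@H](c3ccc(OCc4ccccc4)cc3)Oc3cc(OCc4ccccc4)ccc32)c1OCc1ccccc1 | intermediate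
19 | 1-{2,4,6-tris(benzyloxy)-3-[(2R,4R)-7-(benzyloxy)-2-[4-(benzyloxy)phenyl]chroman-4-yl]phenyl}dodecan-1-one | CCCCCCCCCCCC(=O)c1c(OCc2ccccc2)cc(OCc2ccccc2)c([C@@H]2C[C@H](c3ccc(OCc4ccccc4)cc3)Oc3cc(OCc4ccccc4)ccc32)c1OCc1ccccc1 | intermediate
20 | 1-{2,4,6-trihydroxy-3-[(2R,4R)-7-hydroxy-2-(4-hydroxyphenyl)chroman-4-yl]phenyl}dodecan-1-one | CCCCCCCCCCCC(=O)c1c(O)cc(O)c([C@@H]2C[C@H](c3ccc(O)cc3)Oc3cc(O)ccc32)c1O | target

**Step count**

Total steps: 11. Longest linear sequence: 9 (steps 1, 2, 3, 4, 6, 7, 8, 10, 11).

**Steps most likely to fail**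

Step 4. The enal is hindered by two ortho benzyloxy groups and electron-rich, so iminium formation and β-attack may be slow. A slow catalysed path leaves room for an unselective background reaction and for a second alkylation of the product, which would lower both conversion and enantiomeric purity. The fallback sets out from enal 4 and makes C4–C4a by rhodium-catalysed asymmetric conjugate arylation instead. Commercial 4-bromoresorcinol is protected with MOMCl and iPr2NEt to give 1-bromo-2,4-bis(methoxymethoxy)benzene F1. Bromine–lithium exchange (n-BuLi, THF, −78 °C), B(OiPr)3 and aqueous work-up then give [2,4-bis(methoxymethoxy)phenyl]boronic acid F2. Addition of F2 to 4 with [RhCl(C2H4)2]2 (a monovalent rhodium precursor), a chiral bicyclo[2.2.2]octa-2,5-diene ligand and aqueous KOH in dioxane, with the ligand enantiomer chosen for Si-face delivery, should give (3R)-3-[2,4-bis(methoxymethoxy)phenyl]-3-[2,4,6-tris(benzyloxy)-3-bromophenyl]propanal F3. Aqueous HCl in THF removes both MOM groups, and the freed ortho hydroxyl closes onto the aldehyde, so the fallback comes back to the route at lactol 8.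

Step 7. Equilibration at C2 may stop at a mixture of 2,4-cis and 2,4-trans isomers if the crowded ring D does not favour the equatorial position strongly enough. Prolonged acid could also ionise the C4–ring D bond and erode the C4 configuration. The fallback sets out from triol 12 and sets C2 by kinetic hydride delivery. MnO2 in CH2Cl2 oxidises the activated benzylic alcohol to 1-[4-(benzyloxy)phenyl]-(3R)-3-[2,4,6-tris(benzyloxy)-3-bromophenyl]-3-(2,4-dihydroxyphenyl)propan-1-one F4. Reductive etherification with Et3SiH and BF3·OEt2 in CH2Cl2 at −78 °C then passes through the cyclic 2-aryl oxocarbenium ion. Axial hydride attack on the half-chair with the C4 aryl group equatorial should place the C2 aryl group equatorial and cis to it, so the fallback comes back at flavan 13.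

Step 10. Acyl transfer to the doubly ortho-substituted aryllithium may be slower than proton transfer from the α-CH2 of the amide, which would return the debrominated arene. The fallback sets out from bromide 14 and uses a more electrophilic partner at a lower oxidation level. Aryllithium 17 is generated as in step 10 and quenched with dodecanal at −78 °C to give 1-{2,4,6-tris(benzyloxy)-3-[(2R,4R)-7-(benzyloxy)-2-[4-(benzyloxy)phenyl]chroman-4-yl]phenyl}dodecan-1-ol F5 as a mixture of carbinol epimers. Oxidation with Dess–Martin periodinane in CH2Cl2 buffered with NaHCO3 comes back to the route at ketone 19.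

**Further compounds**

F1 | step 4 | 1-bromo-2,4-bis(methoxymethoxy)benzene | COCOc1ccc(Br)c(OCOC)c1
F2 | step 4 | [2,4-bis(methoxymethoxy)phenyl]boronic acid | COCOc1ccc(B(O)O)c(OCOC)c1
F3 | step 4 | (3R)-3-[2,4-bis(methoxymethoxy)phenyl]-3-[2,4,6-tris(benzyloxy)-3-bromophenyl]propanal | O=CC[C@@H](c1c(OCc2ccccc2)c(Br)c(OCc2ccccc2)cc1OCc1ccccc1)c1ccc(OCOC)cc1OCOC
F4 | step 7 | 1-[4-(benzyloxy)phenyl]-(3R)-3-[2,4,6-tris(benzyloxy)-3-bromophenyl]-3-(2,4-dihydroxyphenyl)propan-1-one | O=C(C[C@@H](c1c(OCc2ccccc2)c(Br)c(OCc2ccccc2)cc1OCc1ccccc1)c1ccc(O)cc1O)c1ccc(OCc2ccccc2)cc1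
F5 | step 10 | 1-{2,4,6-tris(benzyloxy)-3-[(2R,4R)-7-(benzyloxy)-2-[4-(benzyloxy)phenyl]chroman-4-yl]phenyl}dodecan-1-ol | CCCCCCCCCCCC(O)c1c(OCc2ccccc2)cc(OCc2ccccc2)c([C@@H]2C[C@H](c3ccc(OCc4ccccc4)cc3)Oc3cc(OCc4ccccc4)ccc32)c1OCc1ccccc1
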